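## The problem

Numbering: hydrindane atoms C1 to C7a; ring A atoms C1' to C6' with C1' = C6; α is the face of H7a, β the face of H3a.

The target joins an enolised 2-acylcyclohexane-1,3,5-trione (ring A, with the 3-methylbutanoyl group on C3' and two prenyl groups on C5') through the spiro atom C6 to a trans-fused hydrindane. Ring B is C3a, C4, C5, C6, C7, C7a and ring C is C1, C2, C3, C3a, C7a. Five stereocentres have to be set: the tertiary carbinols C1 (OH β) and C4 (OH α, axial), the fusion atoms C3a and C7a, and the quaternary C6. C6 is stereogenic only because its two carbonyl neighbours differ (C2' on the α face next to the acylated C3', C6' on the β face next to the diprenylated C5'), so no reagent can select a face there and an internal relay is needed. C3a can control C7a (trans, and epimerisable while C7 is a carbonyl) and through it C1. The trans fusion then locks ring B as a chair in which the C4 oxygen and the α carbonyl on C6 are 1,3-diaxial, so a γ-lactone between them can fix C4 and C6 together. The C1 hydroxyl is β to C7 and is lost by dehydration or retro-aldol while C7 is a carbonyl; both tertiary alcohols ionise in strong acid; the triketone is open to O-alkylation and retro-Claisen cleavage; the prenyl alkenes would not survive hypochlorite, iodine or stannyl radicals and must come last. Ring C, with C7 on C7a and the C4/C5/methyl unit on C3a, has the carbon skeleton of ring-opened limonene, and the C1 carbinol β to C7 is an aldol retron. The C1–C7a bond can therefore be made by a 5-enolexo aldol of the limonene-derived keto aldehyde, with C3a supplied in the correct absolute configuration by the (R)-terpene.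

## Retrosynthesis

**17 to 15 and 16.** Both C5'–CH2 bonds are cut, leaving the bis-desprenyl trione 15 and prenyl bromide 16. Carrying the prenyl groups earlier would expose them to every electrophilic and radical step, and would require the C5'–C6' bond to be formed between two quaternary carbons. C5' is the only methylene of ring A, so the forward reaction asks only for double C-alkylation in preference to O-alkylation.

**15 to 14.** Ring A is cut at C2'–C3', not at C5'–C6' or C3'–C4'. This cut exposes an ester at C2' that can be tied to the C4 oxygen as a γ-lactone, which makes the two carboxyl carbons on C6 different and carries configuration to the spiro centre. The precursor 14 has one ring fewer and a free chain. The forward reaction is a Dieckmann closure through C3' onto the lactone carbonyl; only C3' can give a six-membered ring, and the aldol mode is blocked because C6 is quaternary.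

**14 to 11 and 12.** The C5'–C6' bond is cut between the free (β) carboxyl of lactone acid 11 and the terminal carbon of 6-methylheptane-2,4-dione 12, which brings all remaining carbons of ring A in one commercial piece. The forward reaction must acylate the diketone dianion at the activated carboxyl (imidazolide 13) and leave the lactone alone.

**11 to 10 to 9 to 8.** The C4–O bond and the C4 methyl hydrogen are removed: 11 comes from iodolactone 10, and 10 from the diacid 9 with an exocyclic methylene on C4. Two stereocentres (C4, C6) vanish, and 9 is the hydrolysis product of the spiro Meldrum's acid 8, which is symmetric at C6. The forward iodolactonisation must choose the α carboxylate and the α face of C4; the locked chair leaves no other option. Direct acid-catalysed lactonisation was set aside because it would ionise the C1 carbinol.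

**8 to 4 and 5.** Ring B is cut at C6–C7 and C5–C6, so that C6 comes from Meldrum's acid 5 acting twice: as Knoevenagel donor towards the aldehyde C7 and as carbanion towards an allylic chloride at C5. Meldrum's acid is preferred to a dialkyl malonate because it condenses at room temperature without base, which a β-hydroxy aldehyde needs, and because its spiro derivative hydrolyses at room temperature. The forward sequence has to spare the free C1 hydroxyl.

**4 to 3.** The C5–Cl bond is removed, leaving the isopropenyl group of 3. The forward reaction is an ene-type chlorination; the 2-substituted allyl unit formed is symmetric, so either terminus may later be attacked.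

**3 to 2.** The C1–C7a bond is cut (aldol retron). This is preferred to any cut inside ring B because it removes one ring and two stereocentres and leaves an acyclic keto aldehyde with a single stereocentre. The forward reaction must give the trans,cis triad and stop before loss of water.

**2 to 1.** The keto aldehyde 2 is the product of oxidative cleavage of the ring alkene of (R)-limonene, most simply from its commercial 1,2-oxide 1 with periodic acid.

## Roads not taken

**Alternative 1:** Ring A is cut at C2'–C3'. In the forward sense the polyanion of the lactone triketone A2, whose γ-lactone joins the α carbonyl on C6 to the C4 oxygen, attacks the lactone carbonyl through C3'. This gives the bis-desprenyl trione A1 and frees the C4 hydroxyl.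
- Merits: the spiro centre is controlled by a rigid template and not by a reagent; no protecting group is needed; the very acidic product anion drives the closure; only C3' can give a six-membered ring.
- Weak points: as the defining step it lies at the end of the sequence, where material is most valuable. It presupposes A2 as a single C4/C6 diastereomer, so it leaves open how the hydrindane and the C1/C3a/C7a triad arise. Retro-Claisen cleavage of the chain, and return of the tertiary alkoxide onto C2', remain open.
- Comparison: for ring A this closure is as good as anything available, and the chosen plan adopts it as step 8 (A2 and A1 have the structures of 14 and 15). What the chosen plan sets against making it the centre of the design is that it answers the earlier question, the origin of three contiguous stereocentres of ring C in enantiopure form, in its second step from a terpene.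

**Alternative 2:** The bonds C2–C3 and C7a–C3a are cut together. The acyclic malonate A4 carries on one arm a 2-(silylmethyl)allyl acetate unit (C7a, C1, C2) and on the other a vinyl ketone (C4, C3a, C3). A zerovalent palladium catalyst formed from Pd(OAc)2 and triisopropyl phosphite ionises it to a trimethylenemethane complex, which adds across the enone and gives the trans-fused methylidene hydrindanone diester A3, closing rings B and C at once.
- Merits: two rings and two C–C bonds in one step; the geminal diester on C6 and a C4 ketone are in place, so the C4 carbinol could come from equatorial addition of a methyl nucleophile and the iodolactonisation/deiodination pair would be unnecessary.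
- Weak points: A3 has no stereocentre beyond the ring fusion, so absolute configuration would rest on a chiral ligand in an intramolecular cycloaddition, where control is less secure than in intermolecular cases. Trans versus cis fusion is substrate-dependent. The C1 carbinol would have to be made from the exocyclic alkene with OH on the β face, for which neither radical hydration nor epoxidation/hydride opening has an obvious bias. The vinyl ketone arm is prone to polymerisation.
- Comparison: in bond-forming economy of the key step and in direct access to the C4 carbinol this road is better. The chosen plan sets against it that C3a comes enantiopure from the terpene, that C7a and C1 are set in the step that closes ring C with the C1 oxygen already present, and that the key step needs no metal, ligand or multistep precursor.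

**Alternative 3:** The bonds C7–C7a and C3a–C4 are cut. (R)-1-Methylcyclopent-2-en-1-ol A7, from ring-closing metathesis of (R)-linalool A8, is converted into its (bromomethyl)dimethylsilyl ether A6. The silylmethyl radical adds 5-exo to C7a, and the C3a radical is trapped anti to the new ring by an alkyl isocyanide, which after loss of its alkyl radical leaves a nitrile and gives the cis-fused siloxane nitrile A5.
- Merits: the C1 carbinol is taken from the chiral pool and not created. The tether forces C7 cis to the C1 oxygen and the trapping anti to it, so the triad follows from geometry and not from an equilibrium.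
- Weak points: isocyanide trapping of a secondary alkyl radical competes poorly with hydrogen transfer and needs a large excess. The nitrile brings only C4, so the C4 methyl and C5 must still be added and the C4 carbinol set without a template. C7 must be unmasked by Tamao oxidation and activated before C6 can be attached. A7 is volatile, and the optical purity of commercial A8 varies.
- Comparison: for the security of the C1 configuration this road is better than an aldol that rests on catalyst control and equilibration. The chosen plan sets against it that one terpene already holds C1 to C5, C7 and both methyl groups, so that after step 2 only C6 has to be added, and that ring B is built without tin, isocyanide or a silicon tether.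

Key step: step 2

Remarks on the chemistry:
- Commercial (R)-limonene 1,2-oxide, sold as the cis/trans mixture at the epoxide and (4R) throughout, is taken as the chiral-pool starting material; both epoxide diastereomers give the same keto aldehyde.
- The target is written as one enol tautomer of the β-triketone; the tautomers interconvert and are treated as one compound.

## Route

Step 1
Reactants: 1 (R)-limonene 1,2-oxide [(4R)-1-methyl-4-(prop-1-en-2-yl)-7-oxabicyclo[4.1.0]heptane, cis/trans mixture at the epoxide]
Product: 2 (3R)-6-oxo-3-(prop-1-en-2-yl)heptanal
Conditions: HIO4·2H2O (1.1 equiv), THF/H2O, 0 °C to rt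
Reagents that add atoms: water, O
Why: Acid-promoted hydrolysis of the trisubstituted epoxide to the 1,2-diol and Malaprade glycol cleavage in the same flask; both epoxide diastereomers converge, and the isopropenyl group and the future C3a centre are not touched.

Step 2
Reactants: 2 (3R)-6-oxo-3-(prop-1-en-2-yl)heptanal
Product: 3 (1S,2R,5R)-2-hydroxy-2-methyl-5-(prop-1-en-2-yl)cyclopentane-1-carbaldehyde (CHO trans to isopropenyl and cis to OH)
Conditions: L-proline (20 mol%), DMF, 0 °C to rt
Reagents that add atoms: none
Why: Enamine aldol: L-proline condenses with the aldehyde to the (E)-enamine, C7a of which adds to the ketone carbon C1 while the carboxylic acid hydrogen-bonds to the ketone oxygen, and hydrolysis of the iminium ion releases 3 and the catalyst. The closest known reaction type is the proline-catalysed intramolecular enolexo aldolisation of keto aldehydes and dialdehydes; the secondary-amine cyclisation of this very keto aldehyde is classical but is usually driven on to the enal. Ring C closes in the 5-(enolexo)-exo-trig mode. C7a is controlled by the resident C3a centre, since bond formation anti to the isopropenyl group gives the trans product, L-proline is expected to favour the same enamine face (matched pair), and C7a stays epimerisable through the enamine so that any cis isomer drains to trans. C1 is controlled by the hydrogen-bonded transition state, which holds the ketone oxygen syn to the enamine carbon C7 and so puts OH cis and CH3 trans to the formyl group. Because the aldol is reversible under the same catalyst, kinetic errors at C1 are corrected by retro-aldol and re-addition towards the isomer that has the formyl group trans to both flanking carbon substituents and an O-H···O=C hydrogen bond. The step needs the aldehyde and not the methyl ketone to form the enamine, which the much faster condensation of proline with an unhindered aldehyde secures, and it needs to stop before water is lost, which the weakly acidic catalyst, low temperature and limited reaction time secure. C3a is not acidic under these conditions and keeps the configuration of the terpene.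

Step 3
Reactants: 3 (1S,2R,5R)-2-hydroxy-2-methyl-5-(prop-1-en-2-yl)cyclopentane-1-carbaldehyde
Product: 4 (1S,2R,5R)-5-(3-chloroprop-1-en-2-yl)-2-hydroxy-2-methylcyclopentane-1-carbaldehyde
Conditions: Ca(OCl)2 (0.6 equiv), solid CO2, CH2Cl2/H2O, 0 °C
Reagents that add atoms: calcium hypochlorite, [Ca+2].[O-]Cl.[O-]Cl
Why: Ene-type allylic chlorination by HOCl, established for isopropenyl terpenoids: the 1,1-disubstituted alkene takes Cl+ at its CH2 terminus and loses a methyl proton, giving the 2-(chloromethyl)vinyl group. The aldehyde should survive brief two-phase hypochlorite at 0 °C, as it does in hypochlorite/nitroxyl alcohol oxidations, and the C1 hydroxyl cannot reach the C4 cation because C1 and C4 are anti across the C7a-C3a bond.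

Step 4
Reactants: 4 (1S,2R,5R)-5-(3-chloroprop-1-en-2-yl)-2-hydroxy-2-methylcyclopentane-1-carbaldehyde; 5 Meldrum's acid (2,2-dimethyl-1,3-dioxane-4,6-dione)
Product: 8 (1R,3aR,7aS)-1-hydroxy-1,2',2'-trimethyl-4-methylideneoctahydrospiro[indene-6,5'-[1,3]dioxane]-4',6'-dione, via alkylidene Meldrum's acid 6 (not isolated), via monoalkyl Meldrum's acid 7 (not isolated)
Conditions: Hantzsch ester (diethyl 2,6-dimethyl-1,4-dihydropyridine-3,5-dicarboxylate, 1.1 equiv), L-proline (10 mol%), CH2Cl2, rt; then solvent exchange, K2CO3 (2.5 equiv), DMF, rt
Reagents that add atoms: none
Why: Three-component organocatalytic reductive alkylation: proline-catalysed Knoevenagel condensation gives 6, which the Hantzsch ester reduces at once by conjugate hydride transfer to 7, so the β-hydroxy aldehyde never meets strong base or heat. K2CO3 then converts 7 (pKa about 5) into its carbanion, which closes ring B by 6-exo-tet C-alkylation of the allylic chloride (SN2 and SN2' give the same product). No stereocentre is formed, because C6 carries two identical acyl groups.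

Step 5
Reactants: 8 (1R,3aR,7aS)-1-hydroxy-1,2',2'-trimethyl-4-methylideneoctahydrospiro[indene-6,5'-[1,3]dioxane]-4',6'-dione
Product: 10 iodolactone acid (1R,3aR,4S,6S,7aS)-1,4-dihydroxy-4-(iodomethyl)-1-methyloctahydro-1H-indene-6,6-dicarboxylic acid 6α,4-lactone, via diacid 9 (not isolated)
Conditions: NaOH (2.5 equiv), THF/H2O, rt; then CO2 to pH 8, I2 (1.5 equiv), KI, 0 °C to rt, dark; Na2S2O3, then cold HCl to pH 2
Reagents that add atoms: sodium hydroxide, [Na+].[OH-]; iodine, II
Why: Hydroxide opens the non-enolisable spiro Meldrum's acid at room temperature to the dicarboxylate of 9 and acetone, and iodolactonisation under bicarbonate buffer follows the classical protocol. The trans fusion locks ring B as a chair in which only the axial (α) carboxylate on C6 can reach C4, so Markovnikov attack on the iodonium ion from the α face gives the γ-lactone. This sets C4 (O axial, CH2I equatorial) and makes C6 stereogenic in the same event (lactone carbonyl α, free CO2H β).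

Step 6
Reactants: 10 iodolactone acid
Product: 11 lactone acid (1R,3aR,4S,6S,7aS)-1,4-dihydroxy-1,4-dimethyloctahydro-1H-indene-6,6-dicarboxylic acid 6α,4-lactone
Conditions: Bu3SnH (1.3 equiv, 0.2 M), AIBN (0.1 equiv), toluene, 80 °C; KF work-up
Reagents that add atoms: none
Why: Radical chain dehalogenation of the primary iodide by the tin hydride; at this stannane concentration hydrogen transfer should outrun a 1,2-acyloxy shift, which the bridged lactone disfavours in any case, and no alkene is present to intercept the radical. No stereocentre is touched.

Step 7
Reactants: 11 lactone acid; 12 6-methylheptane-2,4-dione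
Product: 14 lactone triketone 1-[(1R,3aR,4S,6S,7aS)-6α-carboxy-1,4-dihydroxy-1,4-dimethyloctahydro-1H-inden-6-yl]-7-methyloctane-1,3,5-trione 6α,4-lactone, via acyl imidazolide 13 (not isolated)
Conditions: CDI (1.1 equiv), THF, rt, then argon purge; separately 12 (4.5 equiv), LiN(iPr)2 (9 equiv), THF, -78 to 0 °C; add 13 at -78 °C, warm to -20 °C; cold dilute HCl
Reagents that add atoms: none
Why: CDI converts the acid into the acyl imidazolide 13 and leaves the hindered tertiary alcohol alone; the dianion of 12, formed by kinetic second deprotonation at the methyl group, is acylated at that terminal carbon (Claisen-type acylation of a β-diketone dianion, the standard entry to 1,3,5-triketones). The imidazolide is far more electrophilic than the bridged lactone, so the chain is attached only to the β carbonyl on C6 and the C6 configuration is preserved. Excess dianion takes up the protons of the C1 hydroxyl, imidazole and the product.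

Step 8
Reactants: 14 lactone triketone
Product: 15 (1R,3aR,4S,6S,7aS)-1,4,4'-trihydroxy-1,4-dimethyl-3'-(3-methylbutanoyl)octahydrospiro[indene-6,1'-cyclohexan]-3'-ene-2',6'-dione (bis-desprenyl target)
Conditions: KOt-Bu (3.5 equiv), THF, 0 °C to rt; then cold 1 M HCl
Reagents that add atoms: none
Why: Dieckmann condensation: the triketone dianion attacks the lactone carbonyl through C3' in a 6-(enolexo)-exo-trig closure, the tetrahedral intermediate expels the C4 alkoxide, and the strongly acidic 2-acylcyclohexane-1,3,5-trione is held as its enolate, as in Claisen cyclisations of triketo esters to acylphloroglucinols. C5' cannot give a six-membered ring and the aldol mode is blocked by the quaternary C6. C4 and C6 keep the configurations fixed in step 5.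

Step 9
Reactants: 15 bis-desprenyl target; 16 prenyl bromide (1-bromo-3-methylbut-2-ene)
Product: 17 CNP0198642.2, (1R,3aR,4S,6S,7aS)-1,4,4'-trihydroxy-1,4-dimethyl-3'-(3-methylbutanoyl)-5',5'-bis(3-methylbut-2-en-1-yl)octahydrospiro[indene-6,1'-cyclohexan]-3'-ene-2',6'-dione
Conditions: NaOMe (4 equiv), MeOH, -10 °C; 16 (2.4 equiv), -10 to 0 °C; aq. NH4Cl
Reagents that add atoms: none
Why: Double C-alkylation of the cyclic β-triketone at its only methylene C5', the classical route to geminal diprenyl acylphloroglucinol derivatives of the lupulone type: after the acidic enol is deprotonated, further deprotonation at C5' gives a dianion whose more basic carbon reacts with the allylic bromide, and the protic solvent favours C- over O-alkylation. The tertiary alcohols are not alkylated in methanol and no stereocentre is affected.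

## Compound list

1 | (R)-limonene 1,2-oxide, (4R)-1-methyl-4-(prop-1-en-2-yl)-7-oxabicyclo[4.1.0]heptane, cis/trans mixture at the epoxide | CC12OC1C[C@@H](CC2)C(C)=C | starting material
2 | (3R)-6-oxo-3-(prop-1-en-2-yl)heptanal | O=CC[C@@H](CCC(C)=O)C(C)=C | intermediate
3 | (1S,2R,5R)-2-hydroxy-2-methyl-5-(prop-1-en-2-yl)cyclopentane-1-carbaldehyde | O=C[C@H]1[C@@H](CC[C@@]1(C)O)C(C)=C | intermediate
4 | (1S,2R,5R)-5-(3-chloroprop-1-en-2-yl)-2-hydroxy-2-methylcyclopentane-1-carbaldehyde | O=C[C@H]1[C@@H](CC[C@@]1(C)O)C(=C)CCl | intermediate
5 | Meldrum's acid, 2,2-dimethyl-1,3-dioxane-4,6-dione | CC1(C)OC(=O)CC(=O)O1 | starting material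
6 | 5-{[(1S,2R,5R)-5-(3-chloroprop-1-en-2-yl)-2-hydroxy-2-methylcyclopentyl]methylidene}-2,2-dimethyl-1,3-dioxane-4,6-dione | CC1(C)OC(=O)C(=C[C@H]2[C@@H](CC[C@@]2(C)O)C(=C)CCl)C(=O)O1 | intermediate
7 | 5-{[(1S,2R,5R)-5-(3-chloroprop-1-en-2-yl)-2-hydroxy-2-methylcyclopentyl]methyl}-2,2-dimethyl-1,3-dioxane-4,6-dione | CC1(C)OC(=O)C(C[C@H]2[C@@H](CC[C@@]2(C)O)C(=C)CCl)C(=O)O1 | intermediate
8 | (1R,3aR,7aS)-1-hydroxy-1,2',2'-trimethyl-4-methylideneoctahydrospiro[indene-6,5'-[1,3]dioxane]-4',6'-dione | CC1(C)OC(=O)C2(C[C@H]3[C@@H](CC[C@@]3(C)O)C(=C)C2)C(=O)O1 | intermediate
9 | (1R,3aR,7aS)-1-hydroxy-1-methyl-4-methylideneoctahydro-6H-indene-6,6-dicarboxylic acid | OC(=O)C1(C[C@H]2[C@@H](CC[C@@]2(C)O)C(=C)C1)C(O)=O | intermediate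
10 | iodolactone acid, (1R,3aR,4S,6S,7aS)-1,4-dihydroxy-4-(iodomethyl)-1-methyloctahydro-1H-indene-6,6-dicarboxylic acid 6α,4-lactone | OC(=O)[C@]12C[C@H]3[C@@H](CC[C@@]3(C)O)[C@](CI)(C1)OC2=O | intermediate
11 | lactone acid, (1R,3aR,4S,6S,7aS)-1,4-dihydroxy-1,4-dimethyloctahydro-1H-indene-6,6-dicarboxylic acid 6α,4-lactone | OC(=O)[C@]12C[C@H]3[C@@H](CC[C@@]3(C)O)[C@](C)(C1)OC2=O | intermediate
12 | 6-methylheptane-2,4-dione | CC(C)CC(=O)CC(C)=O | starting material
13 | acyl imidazolide of 11 at the 6β carboxyl | O=C(n1ccnc1)[C@]12C[C@H]3[C@@H](CC[C@@]3(C)O)[C@](C)(C1)OC2=O | intermediate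
14 | lactone triketone, 1-[(1R,3aR,4S,6S,7aS)-6α-carboxy-1,4-dihydroxy-1,4-dimethyloctahydro-1H-inden-6-yl]-7-methyloctane-1,3,5-trione 6α,4-lactone | CC(C)CC(=O)CC(=O)CC(=O)[C@]12C[C@H]3[C@@H](CC[C@@]3(C)O)[C@](C)(C1)OC2=O | intermediate
15 | (1R,3aR,4S,6S,7aS)-1,4,4'-trihydroxy-1,4-dimethyl-3'-(3-methylbutanoyl)octahydrospiro[indene-6,1'-cyclohexan]-3'-ene-2',6'-dione | CC(C)CC(=O)C1=C(O)CC(=O)[C@@]2(C[C@H]3[C@@H](CC[C@@]3(C)O)[C@@](C)(O)C2)C1=O | intermediate
16 | prenyl bromide, 1-bromo-3-methylbut-2-ene | CC(C)=CCBr | starting material
17 | CNP0198642.2, (1R,3aR,4S,6S,7aS)-1,4,4'-trihydroxy-1,4-dimethyl-3'-(3-methylbutanoyl)-5',5'-bis(3-methylbut-2-en-1-yl)octahydrospiro[indene-6,1'-cyclohexan]-3'-ene-2',6'-dione | CC(C)=CCC1(CC=C(C)C)C(=O)[C@@]2(C[C@H]3[C@@H](CC[C@@]3(C)O)[C@@](C)(O)C2)C(=O)C(C(=O)CC(C)C)=C1O | target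

## Step count and least certain steps

Total steps: 9. Longest linear sequence: 9 steps (1 to 17).

**Step 2 (key step).** The aldol may run on to loss of water through the enamine, which would erase C1 and C7a, or equilibration may stop short and leave the C1 epimer. The fallback leaves 2 by the classical route and sets C1 by an epoxidation face instead of an aldol face:
- Piperidinium acetate converts 2 into the enal (S)-2-methyl-5-(prop-1-en-2-yl)cyclopent-1-ene-1-carbaldehyde F1.
- Alkaline hydrogen peroxide (H2O2, NaOH, MeOH, 0 °C), chemoselective for the electron-poor alkene and expected to act anti to the isopropenyl group, gives the epoxy aldehyde (2S)-5-methyl-2-(prop-1-en-2-yl)-6-oxabicyclo[3.1.0]hexane-1-carbaldehyde F2, with the epoxide oxygen trans to the isopropenyl group.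
- Samarium diiodide (SmI2, THF/MeOH, -90 °C) cleaves the Cα–O bond reductively, as established for α,β-epoxy ketones. Protonation of the enolate and equilibration at C7a to the trans isomer return the route to 3.

**Step 3.** Hypochlorous acid may oxidise or α-chlorinate the aldehyde, the carbonic acid medium may promote retro-aldol, and proton loss towards C3a would give the tetrasubstituted alkene. The fallback takes the aldehyde out of play:
- NaBH4 reduces 3 to the diol (1R,2R,3R)-2-(hydroxymethyl)-1-methyl-3-(prop-1-en-2-yl)cyclopentan-1-ol F3.
- The same chlorination gives the chloro diol (1R,2R,3R)-3-(3-chloroprop-1-en-2-yl)-2-(hydroxymethyl)-1-methylcyclopentan-1-ol F4; chloroetherification through the primary alcohol would need a strained trans-fused bicycle.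
- Selective oxidation of the primary alcohol (TEMPO, PhI(OAc)2) returns to 4.

**Step 4.** In 6 or 7 the free C1 hydroxyl may acylate itself on the activated Meldrum's carbonyl (δ-lactone with loss of acetone), 6 may lose water in a vinylogous sense, C7a may epimerise through the enamine, and the catalyst may be alkylated by the allylic chloride. The fallback avoids the condensation and uses Meldrum's acid as a double nucleophile:
- NaBH4 reduces 4 to the chloro diol F4 described under step 3.
- MsCl and Et3N at -20 °C give the primary mesylate [(1R,2R,5R)-5-(3-chloroprop-1-en-2-yl)-2-hydroxy-2-methylcyclopentyl]methyl methanesulfonate F5.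
- Meldrum's acid 5 with K2CO3 in DMF is alkylated first at the allylic chloride and then, intramolecularly, at the mesylate, which returns to 8.

**Step 7.** The dianion may attack the lactone carbonyl as well as the imidazolide, which would break the relay to C6. The second deprotonation of 12 may occur at the isobutyl methylene and give a branched chain. The neopentyl-type carbonyl may react slowly. The fallback replaces the strongly basic dianion by a purified, masked equivalent and the imidazolide by an acid chloride:
- TMSCl and Et3N convert 11 into the trimethylsilyl ester trimethylsilyl ether of 11, F6.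
- (COCl)2 with catalytic DMF converts the silyl ester of F6 under neutral conditions into the acid chloride of 11 with the C1 hydroxyl as its trimethylsilyl ether, F7.
- The dianion of 12 is O-silylated twice with TMSCl and distilled to give 6-methyl-2,4-bis(trimethylsilyloxy)hepta-1,3-diene F8.
- Acylation of F8 at its terminal carbon by F7 (CH2Cl2, -78 to 20 °C), followed by mild aqueous acid, returns to 14.

**Step 9.** O-prenylation may compete, the second alkylation at the now hindered C5' may stall, prenyl bromide may be lost to solvolysis, and the C4 alkoxide may reopen ring A by retro-Claisen attack on C2'. The fallback installs the two side chains in two stages: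
- Allyl bromide under the conditions of step 9 gives the 5',5'-diallyl analogue of 17, F9. Allyl bromide is less hindered and does not solvolyse, and any O-allyl ether can be moved to carbon by Claisen rearrangement or with Pd(PPh3)4, which an O-prenyl ether does not allow without allylic transposition.
- Cross-metathesis with excess 2-methylbut-2-ene and the second-generation Grubbs catalyst (H2IMes)(PCy3)Cl2Ru=CHPh converts both allyl groups into prenyl groups and returns to 17.

## Further compounds

F1 | step 2 | (S)-2-methyl-5-(prop-1-en-2-yl)cyclopent-1-ene-1-carbaldehyde | O=CC1=C(C)CC[C@H]1C(C)=C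
F2 | step 2 | (2S)-5-methyl-2-(prop-1-en-2-yl)-6-oxabicyclo[3.1.0]hexane-1-carbaldehyde, epoxide oxygen trans to the isopropenyl group | O=C[C@@]12O[C@]1(C)CC[C@H]2C(C)=C
F3 | step 3 | (1R,2R,3R)-2-(hydroxymethyl)-1-methyl-3-(prop-1-en-2-yl)cyclopentan-1-ol | OC[C@H]1[C@@H](CC[C@@]1(C)O)C(C)=C
F4 | step 3 | (1R,2R,3R)-3-(3-chloroprop-1-en-2-yl)-2-(hydroxymethyl)-1-methylcyclopentan-1-ol | OC[C@H]1[C@@H](CC[C@@]1(C)O)C(=C)CCl
F5 | step 4 | [(1R,2R,5R)-5-(3-chloroprop-1-en-2-yl)-2-hydroxy-2-methylcyclopentyl]methyl methanesulfonate | CS(=O)(=O)OC[C@H]1[C@@H](CC[C@@]1(C)O)C(=C)CCl
F6 | step 7 | trimethylsilyl ester trimethylsilyl ether of 11 | C[Si](C)(C)OC(=O)[C@]12C[C@H]3[C@@H](CC[C@@]3(C)O[Si](C)(C)C)[C@](C)(C1)OC2=O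
F7 | step 7 | acid chloride of 11 with the C1 hydroxyl as trimethylsilyl ether | ClC(=O)[C@]12C[C@H]3[C@@H](CC[C@@]3(C)O[Si](C)(C)C)[C@](C)(C1)OC2=O
F8 | step 7 | 6-methyl-2,4-bis(trimethylsilyloxy)hepta-1,3-diene | CC(C)CC(O[Si](C)(C)C)=CC(=C)O[Si](C)(C)C
F9 | step 9 | 5',5'-diallyl analogue of 17, (1R,3aR,4S,6S,7aS)-1,4,4'-trihydroxy-1,4-dimethyl-3'-(3-methylbutanoyl)-5',5'-di(prop-2-en-1-yl)octahydrospiro[indene-6,1'-cyclohexan]-3'-ene-2',6'-dione | C=CCC1(CC=C)C(=O)[C@@]2(C[C@H]3[C@@H](CC[C@@]3(C)O)[C@@](C)(O)C2)C(=O)C(C(=O)CC(C)C)=C1O
A1 | alternative 1 | bis-desprenyl trione, (1R,3aR,4S,6S,7aS)-1,4,4'-trihydroxy-1,4-dimethyl-3'-(3-methylbutanoyl)octahydrospiro[indene-6,1'-cyclohexan]-3'-ene-2',6'-dione | CC(C)CC(=O)C1=C(O)CC(=O)[C@@]2(C[C@H]3[C@@H](CC[C@@]3(C)O)[C@@](C)(O)C2)C1=O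
A2 | alternative 1 | lactone triketone, 1-[(1R,3aR,4S,6S,7aS)-6α-carboxy-1,4-dihydroxy-1,4-dimethyloctahydro-1H-inden-6-yl]-7-methyloctane-1,3,5-trione 6α,4-lactone | CC(C)CC(=O)CC(=O)CC(=O)[C@]12C[C@H]3[C@@H](CC[C@@]3(C)O)[C@](C)(C1)OC2=O
A3 | alternative 2 | dimethyl (3aR,7aS)-1-methylidene-4-oxooctahydro-6H-indene-6,6-dicarboxylate | COC(=O)C1(C(=O)OC)C[C@H]2[C@@H](CCC2=C)C(=O)C1
A4 | alternative 2 | dimethyl 2-[2-acetoxy-3-(trimethylsilylmethyl)but-3-en-1-yl]-2-(2-oxobut-3-en-1-yl)propanedioate | COC(=O)C(CC(OC(C)=O)C(=C)C[Si](C)(C)C)(CC(=O)C=C)C(=O)OC
A5 | alternative 3 | cis-fused 1,3,3-trimethyl-2-oxa-3-silabicyclo[3.3.0]octane-6-carbonitrile | C1[C@H]2[C@@H](CC[C@@]2(C)O[Si]1(C)C)C#N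
A6 | alternative 3 | (bromomethyl)dimethyl{[(1R)-1-methylcyclopent-2-en-1-yl]oxy}silane | C1=C[C@](C)(O[Si](C)(C)CBr)CC1
A7 | alternative 3 | (R)-1-methylcyclopent-2-en-1-ol | C1=C[C@](C)(O)CC1
A8 | alternative 3 | (R)-linalool, (3R)-3,7-dimethylocta-1,6-dien-3-ol | CC(C)=CCC[C@@](C)(O)C=C
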